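**Plan**
Numbering: cycloheptane C1 (tertiary carbinol with the butenoyl group), C2 (angelate), C3 (lactone O), C4 (ring-fusion CH), C5 (CH2), C6 (CHOH), C7 (CHMe). The 8-oxabicyclo[3.2.1]octane intermediates keep these numbers (O8 = bridge).
Retrosynthesis: the enone comes from a C1 CH2OH group and the C6 alcohol from a C6 ketone. The C1 hydroxyl and the C5 methylene come from an oxygen bridge C1–O–C5, cut next to that ketone. The lactone comes from a C3 ketone alkylated at C4. C1–C2 and C4–C5 are then cut together as a (4+3) cycloaddition.
Enabling feature: C2(O)–C3(O)–C4 is a masked 1-alkoxy-2-oxyallyl cation. C5–C6–C7–C1, with oxygen on C1 and none on C5, is a 2-substituted furan whose ring oxygen becomes the C1 hydroxyl.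
Forward: the seven-membered ring forms first inside an 8-oxabicyclo[3.2.1]octenone, then the γ-lactone on C3/C4, then C6/C7 on the rigid bicycle, then the bridge is cut and the side chain is finished.
Stereochemistry: a 1-phenylethyl auxiliary on the C2 oxygen fixes C1, C2 and C5 in the cycloaddition. (R)-Lactate triflate (inversion) gives the lactone α-carbon, the bicycle directs C3, C4 and C7, and the C1 hydroxyl directs hydride to C6.

Key step: step 4

Assumption: the 1-phenylethoxy group is taken to cover one cation face (furan adds anti to the phenyl group); the hand of 1-phenylethanol that leads to the drawn configuration of 8 is meant.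

Step 1
Reactants: 1 1,1-dimethoxypropan-2-one; 2 1-phenylethanol (enantiomer chosen for the face required in step 4)
Product: 3 1-methoxy-1-(1-phenylethoxy)propan-2-one (both epimers at the acetal carbon)
Conditions: PPTS (cat.), toluene, 60 °C, MeOH removed under reduced pressure
Reagents that add atoms: none
Why: Acid-catalysed transacetalisation, driven by removal of methanol, swaps one methoxy group for the chiral alkoxy group without touching the carbinol centre of 2; the acetal centre forms as a mixture that is erased when the cation is made.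

Step 2
Reactants: 3 mixed acetal
Product: 4 triethyl{[3-methoxy-3-(1-phenylethoxy)prop-1-en-2-yl]oxy}silane
Conditions: LiN(iPr)2, THF, −78 °C; Et3SiCl, −78 °C → rt
Reagents that add atoms: chlorotriethylsilane CC[Si](Cl)(CC)CC
Why: Kinetic deprotonation at the methyl group (the hindered acetal C–H is left alone) and O-silylation give the silyl enol ether (enolate silylation).

Step 3
Reactants: 5 furfuryl alcohol
Product: 6 tert-butyl(furan-2-ylmethoxy)dimethylsilane
Conditions: TBSCl, imidazole, CH2Cl2, rt
Reagents that add atoms: tert-butylchlorodimethylsilane CC(C)(C)[Si](C)(C)Cl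
Why: Routine silylation of a primary alcohol; it keeps the future C1 substituent at the alcohol level and suppresses ionisation at the furfuryl position.

Step 4
Reactants: 4 silyl enol ether acetal; 6 silylated furan
Product: 8 (1R,2R,5S)-1-{[tert-butyl(dimethyl)silyl]oxymethyl}-2-(1-phenylethoxy)-8-oxabicyclo[3.2.1]oct-6-en-3-one, via 1-alkoxy-2-silyloxyallyl cation triflate 7 (not isolated)
Conditions: TMSOTf (0.1 equiv), CH2Cl2, −95 °C
Reagents that add atoms: none
Why: TMSOTf removes the methoxy group of 4 to give the W-shaped 1-alkoxy-2-silyloxyallyl cation 7, whose three-carbon two-electron π system adds across C2 and C5 of furan 6 in a (4+3) cycloaddition, after which the oxocarbenium ion loses its silyl group to give the C3 ketone and return the silyl triflate. The closest known reaction is the low-temperature cycloaddition of 1-phenylethoxy-substituted silyloxyallyl cations with furan itself. The seven-membered carbocycle closes in a concerted but asynchronous way through the compact transition state, C4–C5 leading and C1–C2 following (in the stepwise limit a 7-(enolendo)-exo-trig attack of the enol ether carbon on the furan-derived oxocarbenium ion), and the oxygen bridge creates the tetrahydrofuran and pyranone rings at the same time. C2 is set by the auxiliary, whose phenyl group is taken to cover one face of the cation, and C1 and C5 follow from suprafacial addition in the compact geometry, which places the alkoxy group equatorial, trans to the oxygen bridge. The step needs the alkoxy-bearing carbon to bond to the substituted furan carbon: the unsubstituted, more electrophilic CH2 terminus pairs first with the unsubstituted, more nucleophilic furan C5, as is known for heteroatom-substituted oxyallyl cations with 2-substituted furans.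

Step 5
Reactants: 9 ethyl (R)-lactate
Product: 10 ethyl (2R)-2-(trifluoromethylsulfonyloxy)propanoate
Conditions: Tf2O, 2,6-lutidine, CH2Cl2, −78 → 0 °C
Reagents that add atoms: trifluoromethanesulfonic anhydride O=S(=O)(OS(=O)(=O)C(F)(F)F)C(F)(F)F
Why: O-Sulfonylation breaks no bond at the stereocentre, so the configuration is retained.

Step 6
Reactants: 8 cycloadduct; 10 lactate triflate
Product: 12 ethyl (2R)-2-[1-(silyloxymethyl)-3-oxo-2-(1-phenylethoxy)-8-oxabicyclo[3.2.1]oct-6-en-4-yl]propanoate (C4 side chain axial), via lithium enolate 11 (not isolated)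
Conditions: LiN(iPr)2, THF, −78 °C; then 10, −78 → −40 °C
Reagents that add atoms: none
Why: The kinetic enolate forms at C4, away from the hindered alkoxy-bearing C2, and displaces the triflate by SN2 (enolate alkylation with an α-triflyloxy ester): attack syn to the oxygen bridge and anti to the C6=C7 bridge puts the side chain axial at C4, and inversion at the lactate carbon sets the future lactone α-carbon as R.

Step 7
Reactants: 12 alkylated ketone
Product: 14 tricyclic cis-fused γ-lactone, via equatorial hydroxy ester 13 (not isolated)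
Conditions: NaBH4, MeOH–CH2Cl2, −40 °C; then CSA (cat.), CH2Cl2, rt
Reagents that add atoms: none
Why: The axial C4 side chain blocks the oxygen-bridge face, so borohydride should enter from the C6=C7 face and give the equatorial C3 alcohol cis to the ester, which closes the cis-fused lactone under acid (ketone reduction, then lactonisation).

Step 8
Reactants: 14 lactone alkene
Product: 15 C6 alcohol (exo hydroxyl, C7 H2)
Conditions: 9-BBN, THF, rt; then 30% H2O2, aq NaOAc, 0 °C
Reagents that add atoms: hydrogen peroxide OO
Why: Hydroboration–oxidation of the strained alkene from the exo face with the bulky borane on C6, the carbon remote from the substituted bridgehead C1; the carbinol configuration is irrelevant because it is oxidised next, and 9-BBN leaves the lactone alone.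

Step 9
Reactants: 15 C6 alcohol
Product: 16 C6 ketone
Conditions: Dess–Martin periodinane, NaHCO3, CH2Cl2, rt
Reagents that add atoms: none
Why: Dess–Martin oxidation of the secondary alcohol gives the ketone that will carry the C7 methylation and later activate the C5–O bond.

Step 10
Reactants: 16 C6 ketone
Product: 18 C6 ketone bearing an exo methyl group on C7, via lithium enolate 17 (not isolated)
Conditions: LiN(SiMe3)2 (1.05 equiv), THF, −78 °C; MeI, −78 °C
Reagents that add atoms: iodomethane CI
Why: C7 is the only enolisable position (C5 is a bridgehead) and the ketone is more acidic than the lactone; the enolate is methylated from the exo face, syn to the oxygen bridge, which sets C7 (kinetic enolate alkylation), and −78 °C keeps the β-alkoxy enolate from opening the bridge.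

Step 11
Reactants: 18 methylated ketone
Product: 19 C2 alcohol
Conditions: H2 (1 atm), Pd(OH)2/C, EtOAc, rt
Reagents that add atoms: none
Why: Hydrogenolysis of the secondary benzylic ether removes the auxiliary; no alkene is present at this stage, and the ketone, lactone and silyl ether survive.

Step 12
Reactants: 19 C2 alcohol; 20 angelic acid
Product: 21 C2 angelate
Conditions: 20, 2,4,6-trichlorobenzoyl chloride, Et3N, toluene, rt; then 19, toluene, 80 °C
Reagents that add atoms: none
Why: Yamaguchi esterification through the mixed anhydride acylates the only free hydroxyl (C6 is still a ketone and the C1 oxygen is still in the bridge); DMAP is left out so that the Z geometry of the angelate is kept.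

Step 13
Reactants: 21 C2 angelate
Product: 22 ring-opened hydroxy ketone (C5 methylene, tertiary C1 hydroxyl)
Conditions: SmI2 (2.5 equiv), THF–MeOH, −78 °C
Reagents that add atoms: none
Why: The ketyl of the C6 ketone expels the α-alkoxy group, so the C5–O bond breaks (reductive cleavage of an α-alkoxy ketone, known for oxa-bridged bicyclic ketones); protonation of the samarium enolate gives the C5 methylene, the C1 hydroxyl keeps the configuration fixed in step 4, and the conjugated ester and lactone are not reduced at −78 °C without HMPA.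

Step 14
Reactants: 22 hydroxy ketone
Product: 23 C1,C6-diol
Conditions: Me4NBH(OAc)3, MeCN–AcOH, −30 °C
Reagents that add atoms: none
Why: Evans–Saksena reduction: the C1 hydroxyl binds the borohydride and delivers hydride to the C6 ketone on its own face, giving the C6 alcohol trans (1,3-anti) to the C1 hydroxyl; esters and lactone are inert to this reagent.

Step 15
Reactants: 23 silyl ether diol
Product: 24 triol
Conditions: HF·pyridine, THF–pyridine, 0 °C → rt
Reagents that add atoms: none
Why: Fluoride cleavage of the primary silyl ether under buffered acidic conditions, chosen to avoid base-induced migration of the angelate.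

Step 16
Reactants: 24 triol
Product: 25 α-hydroxy aldehyde
Conditions: TEMPO (cat.), N-chlorosuccinimide, Bu4NCl, CH2Cl2–aq NaHCO3/K2CO3 (pH 8.6), rt
Reagents that add atoms: none
Why: The oxoammonium-mediated oxidation is selective for the primary alcohol over the secondary C6 and tertiary C1 hydroxyls and stops at the aldehyde.

Step 17
Reactants: 25 aldehyde; 26 (E)-1-bromoprop-1-ene
Product: 27 allylic alcohol (both epimers at the new carbinol carbon)
Conditions: CrCl2 (6 equiv), NiCl2 (cat.), DMF, rt
Reagents that add atoms: none
Why: Nozaki–Hiyama–Kishi coupling: the alkenylchromium species, formed with retention of the E geometry, adds only to the aldehyde in the presence of free hydroxyls, esters and the lactone; the new carbinol centre is removed in the next step.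

Step 18
Reactants: 27 allylic alcohol
Product: 28 target, (3R,3aS,5R,6S,7S,8S,8aR)-7-[(E)-but-2-enoyl]-5,7-dihydroxy-3,6-dimethyl-2-oxooctahydro-2H-cyclohepta[b]furan-8-yl (Z)-2-methylbut-2-enoate
Conditions: MnO2 (activated, excess), CH2Cl2, rt
Reagents that add atoms: none
Why: MnO2 oxidises only the allylic alcohol, giving the E-enone; the non-allylic C6 alcohol and the tertiary C1 alcohol are not touched.

**Compound list**
1 | 1,1-dimethoxypropan-2-one | CC(=O)C(OC)OC | starting material
2 | 1-phenylethanol (one enantiomer; the auxiliary is drawn without its configuration here and in every compound that carries it) | CC(O)c1ccccc1 | starting material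
3 | 1-methoxy-1-(1-phenylethoxy)propan-2-one (both epimers at the acetal carbon) | CC(=O)C(OC)OC(C)c1ccccc1 | intermediate
4 | triethyl{[3-methoxy-3-(1-phenylethoxy)prop-1-en-2-yl]oxy}silane (both acetal epimers) | C=C(O[Si](CC)(CC)CC)C(OC)OC(C)c1ccccc1 | intermediate
5 | furfuryl alcohol (furan-2-ylmethanol) | OCc1ccco1 | starting material
6 | tert-butyl(furan-2-ylmethoxy)dimethylsilane | CC(C)(C)[Si](C)(C)OCc1ccco1 | intermediate
7 | 1-(1-phenylethoxy)-2-(triethylsilyloxy)allyl cation trifluoromethanesulfonate | C=C(O[Si](CC)(CC)CC)C=[O+]C(C)c1ccccc1.[O-]S(=O)(=O)C(F)(F)F | intermediate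
8 | (1R,2R,5S)-1-{[tert-butyl(dimethyl)silyl]oxymethyl}-2-(1-phenylethoxy)-8-oxabicyclo[3.2.1]oct-6-en-3-one; alkoxy group equatorial, trans to the oxygen bridge | CC(c1ccccc1)O[C@H]1C(=O)C[C@H]2C=C[C@@]1(O2)CO[Si](C)(C)C(C)(C)C | intermediate
9 | ethyl (R)-lactate | CCOC(=O)[C@@H](C)O | starting material
10 | ethyl (2R)-2-(trifluoromethylsulfonyloxy)propanoate | CCOC(=O)[C@@H](C)OS(=O)(=O)C(F)(F)F | intermediate
11 | lithium C3–C4 enolate of 8 | CC(c1ccccc1)O[C@H]1C([O-])=C[C@H]2C=C[C@@]1(O2)CO[Si](C)(C)C(C)(C)C.[Li+] | intermediate
12 | ethyl (2R)-2-[1-{[tert-butyl(dimethyl)silyl]oxymethyl}-3-oxo-2-(1-phenylethoxy)-8-oxabicyclo[3.2.1]oct-6-en-4-yl]propanoate; C1, C2, C5 as in 8, C4 side chain axial (cis to the oxygen bridge) | CC(c1ccccc1)O[C@H]1C(=O)[C@H]([C@@H](C)C(=O)OCC)[C@H]2C=C[C@@]1(O2)CO[Si](C)(C)C(C)(C)C | intermediate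
13 | C3 alcohol of 12; hydroxyl equatorial, cis to the oxygen bridge and to the C4 side chain | CC(c1ccccc1)O[C@H]1[C@H](O)[C@H]([C@@H](C)C(=O)OCC)[C@H]2C=C[C@@]1(O2)CO[Si](C)(C)C(C)(C)C | intermediate
14 | tricyclic lactone: 8-oxabicyclo[3.2.1]oct-6-ene with a cis-fused γ-lactone across C3 (O) and C4; lactone α-carbon R, its methyl cis to the C4–C5 bond; C1 CH2OTBS; C2 1-phenylethoxy equatorial | CC(c1ccccc1)O[C@H]1[C@@H]3OC(=O)[C@H](C)[C@@H]3[C@H]2C=C[C@@]1(O2)CO[Si](C)(C)C(C)(C)C | intermediate
15 | as 14 with C6=C7 hydrated: exo C6 hydroxyl (syn to the oxygen bridge), C7 H2 | CC(c1ccccc1)O[C@H]1[C@@H]3OC(=O)[C@H](C)[C@@H]3[C@H]2[C@H](O)C[C@@]1(O2)CO[Si](C)(C)C(C)(C)C | intermediate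
16 | C6 ketone of 15 | CC(c1ccccc1)O[C@H]1[C@@H]3OC(=O)[C@H](C)[C@@H]3[C@H]2C(=O)C[C@@]1(O2)CO[Si](C)(C)C(C)(C)C | intermediate
17 | lithium C6–C7 enolate of 16 | CC(c1ccccc1)O[C@H]1[C@@H]3OC(=O)[C@H](C)[C@@H]3[C@H]2C([O-])=C[C@@]1(O2)CO[Si](C)(C)C(C)(C)C.[Li+] | intermediate
18 | C6 ketone with an exo C7 methyl group (syn to the oxygen bridge) | CC(c1ccccc1)O[C@H]1[C@@H]3OC(=O)[C@H](C)[C@@H]3[C@H]2C(=O)[C@H](C)[C@@]1(O2)CO[Si](C)(C)C(C)(C)C | intermediate
19 | C2 alcohol of 18 (auxiliary removed; hydroxyl equatorial) | O[C@H]1[C@@H]3OC(=O)[C@H](C)[C@@H]3[C@H]2C(=O)[C@H](C)[C@@]1(O2)CO[Si](C)(C)C(C)(C)C | intermediate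
20 | angelic acid, (Z)-2-methylbut-2-enoic acid | C/C=C(/C)C(=O)O | starting material
21 | C2 (Z)-2-methylbut-2-enoate of 19 | C/C=C(/C)C(=O)O[C@H]1[C@@H]3OC(=O)[C@H](C)[C@@H]3[C@H]2C(=O)[C@H](C)[C@@]1(O2)CO[Si](C)(C)C(C)(C)C | intermediate
22 | cycloheptane-fused lactone with C6 ketone, C5 CH2, tertiary C1 hydroxyl and C1 CH2OTBS; C1, C2, C3, C4, C7 and the lactone α-carbon as in the target | C/C=C(/C)C(=O)O[C@H]1[C@@H]2OC(=O)[C@H](C)[C@@H]2CC(=O)[C@H](C)[C@@]1(O)CO[Si](C)(C)C(C)(C)C | intermediate
23 | C6 alcohol of 22, trans to the C1 hydroxyl; all ring centres as in the target | C/C=C(/C)C(=O)O[C@H]1[C@@H]2OC(=O)[C@H](C)[C@@H]2C[C@@H](O)[C@H](C)[C@@]1(O)CO[Si](C)(C)C(C)(C)C | intermediate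
24 | triol: 23 with the C1 CH2OH group free | C/C=C(/C)C(=O)O[C@H]1[C@@H]2OC(=O)[C@H](C)[C@@H]2C[C@@H](O)[C@H](C)[C@@]1(O)CO | intermediate
25 | C1 carbaldehyde (α-hydroxy aldehyde) | C/C=C(/C)C(=O)O[C@H]1[C@@H]2OC(=O)[C@H](C)[C@@H]2C[C@@H](O)[C@H](C)[C@@]1(O)C=O | intermediate
26 | (E)-1-bromoprop-1-ene | C/C=C/Br | starting material
27 | C1 (E)-1-hydroxybut-2-enyl compound (both carbinol epimers) | C/C=C(/C)C(=O)O[C@H]1[C@@H]2OC(=O)[C@H](C)[C@@H]2C[C@@H](O)[C@H](C)[C@@]1(O)C(O)/C=C/C | intermediate
28 | (3R,3aS,5R,6S,7S,8S,8aR)-7-[(E)-but-2-enoyl]-5,7-dihydroxy-3,6-dimethyl-2-oxooctahydro-2H-cyclohepta[b]furan-8-yl (Z)-2-methylbut-2-enoate | C/C=C(/C)C(=O)O[C@H]1[C@@H]2OC(=O)[C@H](C)[C@@H]2C[C@@H](O)[C@H](C)[C@@]1(O)C(=O)/C=C/C | target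

**Totals and risks**
Total step count: 18. Longest linear sequence: 16 steps (steps 1, 2, 4 and 6 to 18).

Step 4. What may go wrong: the furan may be captured at one cation terminus and then rearomatise (Friedel–Crafts alkylation instead of ring closure), the termini may pair in the reverse sense, or the phenylethyl group may discriminate the faces poorly on this more hindered furan. Fallback: generate the oxyallyl species by base from an α-chloro ketone, without silyl group or Lewis acid. The fallback sets out from 2, its hand chosen for the drawn configuration of 8. NaH and racemic epichlorohydrin give the glycidyl ether 2-[(1-phenylethoxy)methyl]oxirane F1. LiCl and AcOH open it to 1-chloro-3-(1-phenylethoxy)propan-2-ol F2, and Dess–Martin oxidation gives 1-chloro-3-(1-phenylethoxy)propan-2-one F3. Treating F3 with Et3N in 2,2,2-trifluoroethanol in the presence of furan 6 performs the same cycloaddition, and the route is rejoined at 8 after separation of isomers.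

Step 6. What may go wrong: the basic enolate may eliminate triflic acid from the secondary triflate, or proton exchange may move the enolate toward C2 and scramble C4. Fallback: build the lactone from a primary two-carbon electrophile and add the methyl group afterwards. The fallback sets out from 8. LiN(iPr)2 and methyl bromoacetate give the axial C4 methyl acetate ketone F4. NaBH4 and then CSA give the nor-methyl cis-lactone F5. LiN(iPr)2 and MeI methylate its enolate on the convex face to give the lactone α-epimer of 14, F6. Deprotonation with LiN(iPr)2 at −78 °C and kinetic protonation with 2,6-di-tert-butylphenol, again from the convex face, invert that centre, and the route is rejoined at 14.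

Step 7. What may go wrong: hydride may be delivered from the face of the oxygen bridge, giving the axial alcohol trans to the ester, which cannot lactonise. Fallback: close the lactone with inversion instead of retention. The fallback sets out from 12. LiBH(s-Bu)3 gives the axial C3 hydroxy ester F7, and LiOH gives the hydroxy acid F8. Mitsunobu lactonisation (PPh3, DIAD) displaces the activated axial hydroxyl from the opposite face by the carboxylate, and the route is rejoined at 14.

**Further compounds**
F1 | step 4 | 2-[(1-phenylethoxy)methyl]oxirane (both oxirane epimers) | CC(c1ccccc1)OCC1CO1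
F2 | step 4 | 1-chloro-3-(1-phenylethoxy)propan-2-ol (both carbinol epimers) | CC(c1ccccc1)OCC(O)CCl
F3 | step 4 | 1-chloro-3-(1-phenylethoxy)propan-2-one | CC(c1ccccc1)OCC(=O)CCl
F4 | step 6 | methyl 2-[1-{[tert-butyl(dimethyl)silyl]oxymethyl}-3-oxo-2-(1-phenylethoxy)-8-oxabicyclo[3.2.1]oct-6-en-4-yl]acetate, side chain axial | CC(c1ccccc1)O[C@H]1C(=O)[C@H](CC(=O)OC)[C@H]2C=C[C@@]1(O2)CO[Si](C)(C)C(C)(C)C
F5 | step 6 | nor-methyl analogue of lactone 14 | CC(c1ccccc1)O[C@H]1[C@@H]3OC(=O)C[C@@H]3[C@H]2C=C[C@@]1(O2)CO[Si](C)(C)C(C)(C)C
F6 | step 6 | epimer of 14 at the lactone α-carbon (methyl on the convex face) | CC(c1ccccc1)O[C@H]1[C@@H]3OC(=O)[C@@H](C)[C@@H]3[C@H]2C=C[C@@]1(O2)CO[Si](C)(C)C(C)(C)C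
F7 | step 7 | C3 epimer of 13 (axial hydroxyl, trans to the C4 side chain) | CC(c1ccccc1)O[C@H]1[C@@H](O)[C@H]([C@@H](C)C(=O)OCC)[C@H]2C=C[C@@]1(O2)CO[Si](C)(C)C(C)(C)C
F8 | step 7 | carboxylic acid of F7 | CC(c1ccccc1)O[C@H]1[C@@H](O)[C@H]([C@@H](C)C(=O)O)[C@H]2C=C[C@@]1(O2)CO[Si](C)(C)C(C)(C)C
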